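The target is a trans-fused hydroazulene (five-membered ring C1–C5, seven-membered ring C1, C5–C10; daucane numbering). Everything rests on the fact that the methyl-bearing quaternary C1 lies β, and the ring-fusion carbon C5 α, to C4 when C4 is a ketone. One operation on a 3-substituted cyclopent-2-enone therefore adds methyl to C1 under chiral copper catalysis and joins the resulting C4–C5 enolate to acrolein (C5–C6). This sets C1, C5 and C6 and delivers both alkenes for a later C7=C8 ring-closing metathesis. The precursor is cyclopent-2-enone carrying at C1 a CH2 (C10) attached to the ethylene ketal of an isopropenyl ketone (C9, C8).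

Key step: step 8

Numbering: daucane numbering is kept for all intermediates. C1 is the quaternary carbon with methyl C15, C2–C3 are ring CH2, C4 is the ketone or carbinol carbon, and C5 is the ring-fusion CH. C6 is the carbinol, C7=C8 carries methyl C14, C9 is the carbonyl and C10 is CH2.
Assumption: the sense of induction of the copper/phosphoramidite catalyst on the key-step enone cannot be predicted with certainty. Both ligand antipodes are accessible, and the one that gives 1R is used.
Remark: the C4 carbinol centre of steps 2–6 is racemic and is erased in step 7. The acetal carbon of the 1-ethoxyethyl (EE) group is an epimer mixture and leaves in step 15.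

Step 1
Reactants: 1 3-ethoxycyclopent-2-en-1-one; 2 N-methoxy-N-methylacetamide
Product: 5 N-methoxy-N-methyl-2-(3-oxocyclopent-1-en-1-yl)acetamide, via lithium enolate 3 (not isolated), via lithium carbinolate adduct 4 (not isolated)
Conditions: 2, LiN(iPr)2, THF, −78 °C; 1, −78 → 0 °C; 1 M HCl, rt
Reagents that add atoms: water, SMILES O
Why: Stork–Danheiser enone transposition: the amide enolate 3 adds 1,2 to the vinylogous ester carbonyl of 1, and aqueous acid ionises the tertiary allylic carbinol and hydrolyses the ethoxyallyl cation, so that the old carbonyl carbon becomes C1 bearing the C10–C9 chain and the old enol ether carbon becomes the C4 ketone.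

Step 2
Reactants: 5 N-methoxy-N-methyl-2-(3-oxocyclopent-1-en-1-yl)acetamide
Product: 6 2-(3-hydroxycyclopent-1-en-1-yl)-N-methoxy-N-methylacetamide (racemic)
Conditions: NaBH4, CeCl3·7H2O, MeOH, −20 → 0 °C
Reagents that add atoms: none
Why: Luche reduction delivers hydride 1,2 to the enone while the Weinreb amide is inert to NaBH4, and it removes the ring carbonyl for the time being because neither the Grignard addition of step 4 nor the ketalisation of step 5 could tell two enone carbonyls apart.

Step 3
Reactants: 6 2-(3-hydroxycyclopent-1-en-1-yl)-N-methoxy-N-methylacetamide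
Product: 7 2-{3-[(tert-butyldimethylsilyl)oxy]cyclopent-1-en-1-yl}-N-methoxy-N-methylacetamide (racemic)
Conditions: TBSCl, imidazole, DMF, rt
Reagents that add atoms: tert-butyldimethylsilyl chloride, SMILES CC(C)(C)[Si](C)(C)Cl
Why: Imidazole-promoted silyl ether formation masks the allylic hydroxyl so that no alkoxide or free allylic alcohol meets the Grignard reagent and the silyl triflate of the next two steps.

Step 4
Reactants: 7 silyl ether Weinreb amide; 8 isopropenylmagnesium bromide
Product: 10 1-{3-[(tert-butyldimethylsilyl)oxy]cyclopent-1-en-1-yl}-3-methylbut-3-en-2-one (racemic), via magnesium hemiaminal chelate 9 (not isolated)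
Conditions: 8, THF, −20 → 0 °C; poured into cold 0.5 M HCl
Reagents that add atoms: none
Why: Weinreb ketone synthesis: the five-membered magnesium chelate 9 holds until the quench so that only one isopropenyl group (C8, C14 and the terminal CH2) is taken up, and the acidic quench protonates the liberated amine before it can add to the new enone.

Step 5
Reactants: 10 isopropenyl ketone
Product: 11 tert-butyldimethyl[(3-{[2-(prop-1-en-2-yl)-1,3-dioxolan-2-yl]methyl}cyclopent-2-en-1-yl)oxy]silane (racemic)
Conditions: (Me3SiOCH2)2, Me3SiOTf (cat), CH2Cl2, −78 → −40 °C; pyridine quench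
Reagents that add atoms: 1,2-bis(trimethylsilyloxy)ethane, SMILES C[Si](C)(C)OCCO[Si](C)(C)C
Why: Noyori ketalisation (silylated diol, catalytic silyl triflate, aprotic, low temperature) turns the only carbonyl group present into the dioxolane without moving the C1=C5 alkene into conjugation and without touching the silyl ether.

Step 6
Reactants: 11 ketal silyl ether
Product: 12 3-{[2-(prop-1-en-2-yl)-1,3-dioxolan-2-yl]methyl}cyclopent-2-en-1-ol (racemic)
Conditions: Bu4NF, THF, 0 °C → rt
Reagents that add atoms: none
Why: Fluoride-induced desilylation runs under non-acidic conditions that leave the dioxolane intact.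

Step 7
Reactants: 12 ketal allylic alcohol
Product: 13 3-{[2-(prop-1-en-2-yl)-1,3-dioxolan-2-yl]methyl}cyclopent-2-en-1-one
Conditions: MnO2 (activated), CH2Cl2, rt
Reagents that add atoms: none
Why: MnO2 allylic oxidation restores the ring enone under neutral heterogeneous conditions and avoids base that could open the ketal by vinylogous β-elimination through C10.

Step 8
Reactants: 13 ketal enone; 14 trimethylaluminium; 15 acrolein
Product: 17 (2S,3R)-2-[(1S)-1-hydroxyprop-2-en-1-yl]-3-methyl-3-{[2-(prop-1-en-2-yl)-1,3-dioxolan-2-yl]methyl}cyclopentan-1-one (1R,5S,6S in daucane numbering), via dimethylaluminium enolate 16 (not isolated)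
Conditions: Cu(OTf)2 (5 mol %), L* (10 mol %), 14 (1.5 equiv), Et2O, −30 °C; then 15 (3 equiv), −78 → −40 °C; aq potassium sodium tartrate; minor C6 epimer removed by chromatography. L* = 2,2'-biphenol-derived phosphoramidite of bis[1-(2-naphthyl)ethyl]amine, the antipode that gives 1R
Reagents that add atoms: none
Why: Transmetalation gives a chiral methylcopper–aluminium species that transfers methyl 1,4 to C1 of 13 (copper-catalysed asymmetric conjugate addition of a trialkylaluminium to a β-substituted cyclic enone), and the dimethylaluminium enolate 16, formed regiospecifically across C4–C5, then attacks acrolein 1,2 (tandem conjugate addition–aldol). No ring is closed, and the two new bonds are C1–CH3 and C5–C6. C1 is set by the ligand, which selects the enone face. C5 is set by the substrate, because the aldehyde approaches 16 on the methyl-bearing face, away from the much larger dioxolanylmethyl arm, so that C6 and C10 end up trans as the trans ring fusion requires. C6 follows from a closed Zimmerman–Traxler chair of the ring-locked E(O)-enolate, which leads to the anti aldol, the relation needed for the 6S carbinol. The step needs 1,4- over 1,2-methyl transfer and survival of the ketal: the soft copper reagent secures the first, and ether-complexed AlMe3 at −30 °C, together with the poor cation stabilisation offered by the unsubstituted isopropenyl terminus, secures the second.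

Step 9
Reactants: 17 aldol
Product: 18 1-ethoxyethyl ether of 17 (epimers at the acetal carbon)
Conditions: ethyl vinyl ether, PPTS (cat), CH2Cl2, 0 °C → rt; all vinyl ether stripped off
Reagents that add atoms: ethyl vinyl ether, SMILES C=COCC
Why: Acid-catalysed addition of the hydroxyl group to ethyl vinyl ether (EE acetal protection) works on hindered β-hydroxy ketones without retro-aldol cleavage, and an acetal is preferred to a silyl ether because O6 will sit 1,3 to the C4 alkoxide of step 14, to which silicon could migrate.

Step 10
Reactants: 18 EE-protected diene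
Product: 19 (1R,5S,6S)-6-(1-ethoxyethoxy)-9,9-(ethylenedioxy)-11,12,13-trinordauc-7-en-4-one (trans-fused hydroazulenone: H5 α; C15 β; O6 α)
Conditions: second-generation Hoveyda–Grubbs catalyst (5–10 mol %), toluene (0.005 M), 80 °C, argon sparge
Reagents that add atoms: none
Why: Ring-closing metathesis: the catalyst loads on the monosubstituted C7 vinyl group and closes onto the isopropenyl group to give the trisubstituted C7=C8 alkene of the seven-membered ring, the trans arms on C1 and C5 being within reach and loss of ethene driving the reaction.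

Step 11
Reactants: 19 hydroazulenone; 20 isopropylmagnesium chloride
Product: 21 (1R,4R,5S,6S)-6-(1-ethoxyethoxy)-9,9-(ethylenedioxy)dauc-7-en-4-ol
Conditions: CeCl3 (anhydrous), 20, THF, −78 °C, 1 h; then 19, −78 → 0 °C; aq NaHCO3
Reagents that add atoms: none
Why: Organocerium 1,2-addition: the weakly basic reagent avoids enolisation at C3 or C5 and β-hydride reduction, and it should attack C4 from the α face, the side of H5, because the β face is screened by the angular methyl C15, which sets 4R with hydroxyl β and isopropyl α.

Step 12
Reactants: 22 4-hydroxybenzoic acid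
Product: 23 tert-butyldimethylsilyl 4-[(tert-butyldimethylsilyl)oxy]benzoate
Conditions: TBSCl (2.3 equiv), imidazole, DMF, rt
Reagents that add atoms: tert-butyldimethylsilyl chloride, SMILES CC(C)(C)[Si](C)(C)Cl
Why: Exhaustive imidazole-promoted silylation covers the phenol and turns the acid into a silyl ester, the direct precursor of the acid chloride.

Step 13
Reactants: 23 bis-silyl derivative
Product: 24 4-[(tert-butyldimethylsilyl)oxy]benzoyl chloride
Conditions: (COCl)2, DMF (cat), CH2Cl2, 0 °C → rt; volatiles removed under high vacuum
Reagents that add atoms: oxalyl chloride, SMILES O=C(Cl)C(=O)Cl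
Why: The chloroiminium salt from oxalyl chloride and DMF converts silyl esters into acid chlorides without release of HCl, so the aryl silyl ether survives.

Step 14
Reactants: 21 tertiary carbinol; 24 acid chloride
Product: 26 (1R,4R,5S,6S)-6-(1-ethoxyethoxy)-9,9-(ethylenedioxy)dauc-7-en-4-yl 4-[(tert-butyldimethylsilyl)oxy]benzoate, via lithium alkoxide 25 (not isolated)
Conditions: n-BuLi, THF, −78 °C; 24, −78 °C → rt; aq NaHCO3
Reagents that add atoms: none
Why: O-Acylation of a preformed lithium tert-alkoxide with an aroyl chloride is the classical route to esters of hindered tertiary alcohols, it touches no stereocentre, and the acetal on O6 can neither migrate nor be acylated.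

Step 15
Reactants: 26 protected ester
Product: 27 (1R,4R,5S,6S)-6-hydroxy-9-oxodauc-7-en-4-yl 4-hydroxybenzoate (target)
Conditions: 48% aq HF, MeCN, 0 °C → rt; pH 7 buffer work-up
Reagents that add atoms: water, SMILES O
Why: Aqueous HF supplies in one pot the mild acid that hydrolyses the EE acetal and the allylic dioxolane and the fluoride that cleaves the aryl silyl ether, while the absence of base prevents acyl shift from O4 to the neighbouring O6 and isomerisation of the γ-hydroxy enone, and the acid is too weak to ionise the tertiary ester.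

Compound list
1 | 3-ethoxycyclopent-2-en-1-one | CCOC1=CC(=O)CC1 | starting material
2 | N-methoxy-N-methylacetamide | CC(=O)N(C)OC | starting material
3 | lithium enolate of 2 | C=C(O[Li])N(C)OC | intermediate
4 | lithium 3-ethoxy-1-{2-[methoxy(methyl)amino]-2-oxoethyl}cyclopent-2-en-1-olate (racemic) | CCOC1=CC(O[Li])(CC(=O)N(C)OC)CC1 | intermediate
5 | N-methoxy-N-methyl-2-(3-oxocyclopent-1-en-1-yl)acetamide | CON(C)C(=O)CC1=CC(=O)CC1 | intermediate
6 | 2-(3-hydroxycyclopent-1-en-1-yl)-N-methoxy-N-methylacetamide (racemic) | CON(C)C(=O)CC1=CC(O)CC1 | intermediate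
7 | 2-{3-[(tert-butyldimethylsilyl)oxy]cyclopent-1-en-1-yl}-N-methoxy-N-methylacetamide (racemic) | CON(C)C(=O)CC1=CC(O[Si](C)(C)C(C)(C)C)CC1 | intermediate
8 | isopropenylmagnesium bromide | CC(=C)[Mg]Br | starting material
9 | magnesium hemiaminal chelate from 7 and 8 | CC(=C)C(O[Mg]Br)(CC1=CC(O[Si](C)(C)C(C)(C)C)CC1)N(C)OC | intermediate
10 | 1-{3-[(tert-butyldimethylsilyl)oxy]cyclopent-1-en-1-yl}-3-methylbut-3-en-2-one (racemic) | CC(=C)C(=O)CC1=CC(O[Si](C)(C)C(C)(C)C)CC1 | intermediate
11 | tert-butyldimethyl[(3-{[2-(prop-1-en-2-yl)-1,3-dioxolan-2-yl]methyl}cyclopent-2-en-1-yl)oxy]silane (racemic) | CC(=C)C1(CC2=CC(O[Si](C)(C)C(C)(C)C)CC2)OCCO1 | intermediate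
12 | 3-{[2-(prop-1-en-2-yl)-1,3-dioxolan-2-yl]methyl}cyclopent-2-en-1-ol (racemic) | CC(=C)C1(CC2=CC(O)CC2)OCCO1 | intermediate
13 | 3-{[2-(prop-1-en-2-yl)-1,3-dioxolan-2-yl]methyl}cyclopent-2-en-1-one | O=C1CCC(CC2(OCCO2)C(C)=C)=C1 | intermediate
14 | trimethylaluminium | C[Al](C)C | starting material
15 | acrolein | C=CC=O | starting material
16 | dimethylaluminium C4–C5 enolate (1R) | C[Al](C)OC1=C[C@@](C)(CC2(OCCO2)C(C)=C)CC1 | intermediate
17 | (2S,3R)-2-[(1S)-1-hydroxyprop-2-en-1-yl]-3-methyl-3-{[2-(prop-1-en-2-yl)-1,3-dioxolan-2-yl]methyl}cyclopentan-1-one | C=C[C@H](O)[C@H]1C(=O)CC[C@]1(C)CC2(OCCO2)C(C)=C | intermediate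
18 | 1-ethoxyethyl ether of 17 (epimers at the acetal carbon) | C=C[C@H](OC(C)OCC)[C@H]1C(=O)CC[C@]1(C)CC2(OCCO2)C(C)=C | intermediate
19 | (1R,5S,6S)-6-(1-ethoxyethoxy)-9,9-(ethylenedioxy)-11,12,13-trinordauc-7-en-4-one | CC1=C[C@H](OC(C)OCC)[C@@H]2[C@](C)(CCC2=O)CC13OCCO3 | intermediate
20 | isopropylmagnesium chloride | CC(C)[Mg]Cl | starting material
21 | (1R,4R,5S,6S)-6-(1-ethoxyethoxy)-9,9-(ethylenedioxy)dauc-7-en-4-ol | CC1=C[C@H](OC(C)OCC)[C@@H]2[C@](C)(CC[C@@]2(O)C(C)C)CC13OCCO3 | intermediate
22 | 4-hydroxybenzoic acid | OC(=O)c1ccc(O)cc1 | starting material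
23 | tert-butyldimethylsilyl 4-[(tert-butyldimethylsilyl)oxy]benzoate | CC(C)(C)[Si](C)(C)OC(=O)c1ccc(O[Si](C)(C)C(C)(C)C)cc1 | intermediate
24 | 4-[(tert-butyldimethylsilyl)oxy]benzoyl chloride | O=C(Cl)c1ccc(O[Si](C)(C)C(C)(C)C)cc1 | intermediate
25 | lithium alkoxide of 21 | CC1=C[C@H](OC(C)OCC)[C@@H]2[C@](C)(CC[C@@]2(O[Li])C(C)C)CC13OCCO3 | intermediate
26 | (1R,4R,5S,6S)-6-(1-ethoxyethoxy)-9,9-(ethylenedioxy)dauc-7-en-4-yl 4-[(tert-butyldimethylsilyl)oxy]benzoate | CC1=C[C@H](OC(C)OCC)[C@@H]2[C@](C)(CC[C@@]2(OC(=O)c4ccc(O[Si](C)(C)C(C)(C)C)cc4)C(C)C)CC13OCCO3 | intermediate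
27 | (1R,4R,5S,6S)-6-hydroxy-9-oxodauc-7-en-4-yl 4-hydroxybenzoate | CC1=C[C@H](O)[C@@H]2[C@](C)(CC[C@@]2(OC(=O)c2ccc(O)cc2)C(C)C)CC1=O | target

Total step count: 15. Longest linear sequence: 13 (steps 1–11, 14, 15).

Steps most likely to fail

Step 8. Methyl transfer to a cyclopentenone whose β-substituent is neopentyl-like may be slow. Capture of the crowded aluminium enolate by acrolein may also lag behind methyl transfer to the aldehyde and retro-aldol equilibration, with loss of control at C6. The fallback splits the operation and changes the enolate metal. Setting out from 13, the same conjugate addition is run and enolate 16 is silylated with Me3SiOTf at −78 °C to the trimethylsilyl enol ether F1, which is isolated and checked for enantiopurity. MeLi in THF then releases the regiodefined lithium enolate F2. This adds to 15 at −78 °C under kinetic control through the same closed chair and returns to the route at 17.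

Step 14. The lithium alkoxide lies buried between the isopropyl group, the ring fusion and the O6 acetal, so acyl transfer may be too slow to compete with decay of the acid chloride. The fallback sets out from 19 and lowers the bulk next to O4. Isopropenylcerium dichloride, made from 8 and CeCl3, adds from the α face to give the isopropenyl carbinol F3. n-BuLi converts it into the lithium alkoxide F4, and 24 acylates this flatter, less shielded centre to the isopropenyl ester F5. Chemoselective hydrogenation of the 1,1-disubstituted alkene with RhCl(PPh3)3 and H2 in benzene leaves the flanked trisubstituted C7=C8 alkene alone and returns to the route at 26.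

Step 10. The catalyst may load on the C7 vinyl group but fail to engage the isopropenyl group next to the fully substituted ketal carbon, so that oligomerisation through the vinyl ends and catalyst decay take over. The fallback postpones ring closure until C9 is a planar carbonyl. Setting out from 18, isopropylcerium dichloride adds to C4 anti to the C5 side chain to give the monocyclic tertiary carbinol F6. n-BuLi gives its lithium alkoxide F7, and 24 gives the monocyclic ester F8. Aqueous HF in MeCN strips the acetal, the ketal and the silyl ether to the seco hydroxy dienone F9. Ring-closing metathesis of its allylic alcohol vinyl group with the isopropenyl ketone (second-generation Hoveyda–Grubbs catalyst, CH2Cl2, reflux) returns to the route at 27.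

Further compounds
F1 | step 8 | trimethylsilyl enol ether of the (1R) conjugate adduct | C[Si](C)(C)OC1=C[C@@](C)(CC2(OCCO2)C(C)=C)CC1
F2 | step 8 | lithium C4–C5 enolate of the (1R) conjugate adduct | [Li]OC1=C[C@@](C)(CC2(OCCO2)C(C)=C)CC1
F3 | step 14 | isopropenyl carbinol (4β-OH, 4α-isopropenyl analogue of 21) | CC1=C[C@H](OC(C)OCC)[C@@H]2[C@](C)(CC[C@@]2(O)C(C)=C)CC13OCCO3
F4 | step 14 | lithium alkoxide of F3 | CC1=C[C@H](OC(C)OCC)[C@@H]2[C@](C)(CC[C@@]2(O[Li])C(C)=C)CC13OCCO3
F5 | step 14 | isopropenyl analogue of ester 26 | CC1=C[C@H](OC(C)OCC)[C@@H]2[C@](C)(CC[C@@]2(OC(=O)c4ccc(O[Si](C)(C)C(C)(C)C)cc4)C(C)=C)CC13OCCO3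
F6 | step 10 | monocyclic tertiary carbinol (isopropyl adduct of 18) | C=C[C@H](OC(C)OCC)[C@@H]2[C@](C)(CC[C@@]2(O)C(C)C)CC3(OCCO3)C(C)=C
F7 | step 10 | lithium alkoxide of F6 | C=C[C@H](OC(C)OCC)[C@@H]2[C@](C)(CC[C@@]2(O[Li])C(C)C)CC3(OCCO3)C(C)=C
F8 | step 10 | monocyclic 4-[(tert-butyldimethylsilyl)oxy]benzoate | C=C[C@H](OC(C)OCC)[C@@H]2[C@](C)(CC[C@@]2(OC(=O)c4ccc(O[Si](C)(C)C(C)(C)C)cc4)C(C)C)CC3(OCCO3)C(C)=C
F9 | step 10 | seco hydroxy dienone 4-hydroxybenzoate | C=C[C@H](O)[C@@H]2[C@](C)(CC[C@@]2(OC(=O)c4ccc(O)cc4)C(C)C)CC(=O)C(C)=C
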